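**Retrosynthetic overview**
- The target is a 19-membered ring: ring A–O–ring B–CH2CH2–ring C–O–ring D–CH2CH2–back to ring A. The strategy rests on ring A, where the central C–OH lies between the carbon bearing the ether oxygen to ring B and a second C–OH; this is the pattern left when an oxidised 2,6-dibromophenol is captured at one ortho carbon by a phenol oxygen and the surviving bromine is later exchanged for oxygen.
- Key disconnection: the ring A carbon–O(ring B) bond, formed by anodic oxidation of a seco bisphenol (ring A 2,6-dibromophenol, ring B 2,6-dichlorophenol, ring C as dimethyl ether). The macrocycle is the only ring formed; the four benzene rings are bought.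
- The seco bisphenol comes from a ring C–O–ring D diaryl ether (Ullmann) with a benzylic phosphonium arm on ring C and a benzylic phosphonate arm on ring D, used in turn (Wittig with the ring B aldehyde, Horner–Wadsworth–Emmons with the ring A aldehyde), then one diimide reduction of both alkenes.
- After ring closure: zinc rearomatisation, copper-catalysed exchange of the last bromine for methoxy, hydrogenolysis of the chlorines, BBr3 demethylation.

Key step: step 10

Remark on the chemistry: the target has no stereocentre (the one that arises in the dienone is racemic and is erased in step 11), and diethyl (3-bromobenzyl)phosphonate is taken as a purchasable reagent.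

**Route**

Step 1
Reactants: 1 3-hydroxy-4,5-dimethoxybenzaldehyde
Product: 2 5-(hydroxymethyl)-2,3-dimethoxyphenol
Conditions: NaBH4, MeOH, 0 °C
Reagents that add atoms: none
Why: Chemoselective borohydride reduction of the aryl aldehyde to the benzylic alcohol, with phenol and methyl ethers inert.

Step 2
Reactants: 2 5-(hydroxymethyl)-2,3-dimethoxyphenol; 3 diethyl (3-bromobenzyl)phosphonate
Product: 4 diethyl {3-[5-(hydroxymethyl)-2,3-dimethoxyphenoxy]benzyl}phosphonate
Conditions: CuI (10 mol %), N,N-dimethylglycine hydrochloride (30 mol %), Cs2CO3, dioxane, 90 °C, Ar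
Reagents that add atoms: none
Why: Ullmann-type copper-catalysed O-arylation in which only the phenoxide formed by Cs2CO3 couples with the aryl bromide, the neutral benzylic alcohol and the phosphonate ester being spectators under carbonate conditions.

Step 3
Reactants: 4 diethyl {3-[5-(hydroxymethyl)-2,3-dimethoxyphenoxy]benzyl}phosphonate
Product: 5 {3-[3-(diethoxyphosphorylmethyl)phenoxy]-4,5-dimethoxybenzyl}triphenylphosphonium bromide
Conditions: PPh3·HBr, MeCN, 80 °C
Reagents that add atoms: triphenylphosphine hydrobromide, [Br-].c1ccc(cc1)[PH+](c1ccccc1)c1ccccc1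
Why: Direct phosphonium salt formation from an electron-rich (para-methoxy) benzylic alcohol by acid-promoted displacement of water and quaternisation of PPh3, the weakly acidic reagent leaving the diethyl phosphonate intact.

Step 4
Reactants: 6 3,5-dichloro-4-hydroxybenzaldehyde
Product: 7 3,5-dichloro-4-(methoxymethoxy)benzaldehyde
Conditions: MOMCl, iPr2NEt, CH2Cl2, 0 °C → rt
Reagents that add atoms: chloromethyl methyl ether, COCCl
Why: O-alkylation of the acidic 2,6-dichlorophenoxide with the reactive chloromethyl ether (Williamson-type acetal formation) masks the phenol against the bases that follow.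

Step 5
Reactants: 5 {3-[3-(diethoxyphosphorylmethyl)phenoxy]-4,5-dimethoxybenzyl}triphenylphosphonium bromide; 7 3,5-dichloro-4-(methoxymethoxy)benzaldehyde
Product: 9 diethyl [3-(5-{2-[3,5-dichloro-4-(methoxymethoxy)phenyl]ethenyl}-2,3-dimethoxyphenoxy)benzyl]phosphonate (E/Z mixture expected), via phosphonium ylide 8 (not isolated)
Conditions: K2CO3, 18-crown-6 (cat.), CH2Cl2, reflux
Reagents that add atoms: none
Why: Wittig olefination under solid–liquid phase-transfer conditions, where carbonate deprotonates only the benzylic phosphonium (far more acidic than the benzylic phosphonate), so the ring B aldehyde is attached to the ring C arm alone and the alkene geometry is irrelevant because step 8 reduces it.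

Step 6
Reactants: 10 3,5-dibromo-4-hydroxybenzaldehyde
Product: 11 3,5-dibromo-4-(methoxymethoxy)benzaldehyde
Conditions: MOMCl, iPr2NEt, CH2Cl2, 0 °C → rt
Reagents that add atoms: chloromethyl methyl ether, COCCl
Why: The same Williamson-type MOM protection, applied to the 2,6-dibromophenol.

Step 7
Reactants: 9 diethyl [3-(5-{2-[3,5-dichloro-4-(methoxymethoxy)phenyl]ethenyl}-2,3-dimethoxyphenoxy)benzyl]phosphonate; 11 3,5-dibromo-4-(methoxymethoxy)benzaldehyde
Product: 13 1,3-dibromo-5-[(E)-2-(3-{5-[2-(3,5-dichloro-4-(methoxymethoxy)phenyl)ethenyl]-2,3-dimethoxyphenoxy}phenyl)ethenyl]-2-(methoxymethoxy)benzene (bis-stilbene), via potassium phosphonate carbanion 12 (not isolated)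
Conditions: KOtBu, THF, 0 °C; then 11, 0 °C → rt
Reagents that add atoms: none
Why: Horner–Wadsworth–Emmons olefination of the benzylic phosphonate carbanion with the aryl aldehyde should give the E stilbene, with aryl halides and MOM acetals inert to KOtBu at this temperature.

Step 8
Reactants: 13 bis-stilbene
Product: 14 1,3-dibromo-5-[2-(3-{5-[2-(3,5-dichloro-4-(methoxymethoxy)phenyl)ethyl]-2,3-dimethoxyphenoxy}phenyl)ethyl]-2-(methoxymethoxy)benzene (bis-bibenzyl bis-MOM ether)
Conditions: TsNHNH2 (excess, in portions), NaOAc, DME/H2O, reflux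
Reagents that add atoms: none
Why: Diimide generated in situ from tosylhydrazide reduces both stilbene C=C bonds by concerted syn hydrogen transfer and leaves aryl C–Br, aryl C–Cl and the MOM acetals untouched, which catalytic hydrogenation would not guarantee.

Step 9
Reactants: 14 bis-bibenzyl bis-MOM ether
Product: 15 2,6-dibromo-4-[2-(3-{5-[2-(3,5-dichloro-4-hydroxyphenyl)ethyl]-2,3-dimethoxyphenoxy}phenyl)ethyl]phenol (seco bisphenol)
Conditions: HCl (cat.), MeOH/THF, 50 °C
Reagents that add atoms: none
Why: Acid-catalysed acetal exchange with methanol removes both MOM groups while aryl methyl ethers and the diaryl ether are stable.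

Step 10
Reactants: 15 seco bisphenol
Product: 17 macrocyclic ring A 6-aryloxy-2,6-dibromocyclohexa-2,4-dienone (racemic; ring B oxygen on C6), via ring A phenoxonium ion 16 (not isolated)
Conditions: constant-current electrolysis (undivided cell, glassy-carbon anode, Pt cathode), LiClO4, MeOH, ca. 1 mM, rt; crude dienone carried on
Reagents that add atoms: none
Why: Anodic loss of two electrons and a proton from the ring A 2,6-dibromophenol gives phenoxonium ion 16, which the phenolic oxygen of ring B traps at a bromine-bearing ortho carbon to give the 6-aryloxy-6-bromocyclohexa-2,4-dienone. The closest known reaction type is the anodic or Tl(NO3)3-mediated oxidation of 2,6-dihalophenols to ortho-aryloxy halodienones, used for isodityrosine-type diaryl ethers. The 19-membered ring closes by intramolecular capture of the electrophilic ring A carbon by the ring B oxygen nucleophile (macro-etherification) at high dilution. The one new stereocentre, the quaternary C(Br)(OAr) carbon, forms as a racemate without control, and none is needed because step 11 removes it. The step needs oxidation of ring A alone and attack through oxygen: the dibromophenol oxidises at a lower potential than the dichlorophenol and than the methylated ring C, and ring B can react only at oxygen because both its ortho carbons carry chlorine and its para carbon carries the ethylene bridge. Capture at the para carbon of ring A by methanol or phenol would give quinol-ether dienones, which the zinc treatment of step 11 should return to 15.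

Step 11
Reactants: 17 macrocyclic bromodienone
Product: 18 macrocyclic bromophenol (ring A: 2-aryloxy-6-bromo-4-alkylphenol; ring B 2,6-dichloro; ring C dimethyl ether)
Conditions: Zn dust, AcOH/THF, rt
Reagents that add atoms: none
Why: Zinc reduces the α-bromo ketone C–Br bond of the dienone to the zinc dienolate, which is the phenoxide of rearomatised ring A, erasing the stereocentre, while aryl halides are not reduced under these conditions.

Step 12
Reactants: 18 macrocyclic bromophenol
Product: 19 macrocyclic methoxyphenol (ring A: 2-aryloxy-6-methoxy-4-alkylphenol; ring B 2,6-dichloro)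
Conditions: NaOMe (excess), CuBr (20 mol %), EtOAc (cat.), MeOH/DMF, 110 °C, Ar; aq. HCl work-up
Reagents that add atoms: sodium methoxide, [Na+].[O-]C
Why: Copper-catalysed Ullmann-type methoxylation of an ortho-bromophenoxide (the reaction type that turns 5-bromovanillin into syringaldehyde), with the unactivated aryl chlorides of ring B inert to CuBr/NaOMe at this temperature.

Step 13
Reactants: 19 macrocyclic methoxyphenol
Product: 20 dechlorinated macrocycle (ring B para-phenylene; ring A 2-aryloxy-6-methoxyphenol; ring C dimethyl ether)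
Conditions: H2 (3 atm), 10% Pd/C, Et3N, MeOH/EtOAc, rt
Reagents that add atoms: none
Why: Palladium-catalysed hydrogenolysis of the two aryl C–Cl bonds with amine as HCl scavenger, under which diaryl ethers, methyl ethers and the bibenzyl bridges are stable.

Step 14
Reactants: 20 dechlorinated macrocycle
Product: 21 CNP0511668.0 (target)
Conditions: BBr3 (excess), CH2Cl2, −78 °C → rt; MeOH then H2O quench, under Ar
Reagents that add atoms: none
Why: BBr3 cleaves the three aryl methyl ethers by Lewis-acid activation and bromide attack at methyl, leaving the diaryl ether C–O bonds intact.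

**Compound list**
1 | 3-hydroxy-4,5-dimethoxybenzaldehyde | COc1cc(C=O)cc(O)c1OC | starting material
2 | 5-(hydroxymethyl)-2,3-dimethoxyphenol | COc1cc(CO)cc(O)c1OC | intermediate
3 | diethyl (3-bromobenzyl)phosphonate | CCOP(=O)(Cc1cccc(Br)c1)OCC | starting material
4 | diethyl {3-[5-(hydroxymethyl)-2,3-dimethoxyphenoxy]benzyl}phosphonate | CCOP(=O)(Cc1cccc(Oc2cc(CO)cc(OC)c2OC)c1)OCC | intermediate
5 | {3-[3-(diethoxyphosphorylmethyl)phenoxy]-4,5-dimethoxybenzyl}triphenylphosphonium bromide | [Br-].CCOP(=O)(Cc1cccc(Oc2cc(C[P+](c3ccccc3)(c3ccccc3)c3ccccc3)cc(OC)c2OC)c1)OCC | intermediate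
6 | 3,5-dichloro-4-hydroxybenzaldehyde | O=Cc1cc(Cl)c(O)c(Cl)c1 | starting material
7 | 3,5-dichloro-4-(methoxymethoxy)benzaldehyde | COCOc1c(Cl)cc(C=O)cc1Cl | intermediate
8 | phosphonium ylide of 5 (not isolated) | CCOP(=O)(Cc1cccc(Oc2cc(C=P(c3ccccc3)(c3ccccc3)c3ccccc3)cc(OC)c2OC)c1)OCC | intermediate
9 | diethyl [3-(5-{2-[3,5-dichloro-4-(methoxymethoxy)phenyl]ethenyl}-2,3-dimethoxyphenoxy)benzyl]phosphonate (E/Z mixture) | CCOP(=O)(Cc1cccc(Oc2cc(C=Cc3cc(Cl)c(OCOC)c(Cl)c3)cc(OC)c2OC)c1)OCC | intermediate
10 | 3,5-dibromo-4-hydroxybenzaldehyde | O=Cc1cc(Br)c(O)c(Br)c1 | starting material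
11 | 3,5-dibromo-4-(methoxymethoxy)benzaldehyde | COCOc1c(Br)cc(C=O)cc1Br | intermediate
12 | potassium phosphonate carbanion of 9 (not isolated) | [K+].CCOP(=O)([CH-]c1cccc(Oc2cc(C=Cc3cc(Cl)c(OCOC)c(Cl)c3)cc(OC)c2OC)c1)OCC | intermediate
13 | bis-stilbene (E at the ring A–ring D alkene; ring B–ring C alkene E/Z) | COCOc1c(Br)cc(/C=C/c2cccc(Oc3cc(C=Cc4cc(Cl)c(OCOC)c(Cl)c4)cc(OC)c3OC)c2)cc1Br | intermediate
14 | bis-bibenzyl bis-MOM ether | COCOc1c(Br)cc(CCc2cccc(Oc3cc(CCc4cc(Cl)c(OCOC)c(Cl)c4)cc(OC)c3OC)c2)cc1Br | intermediate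
15 | seco bisphenol (ring A 2,6-dibromophenol, ring B 2,6-dichlorophenol) | Oc1c(Br)cc(CCc2cccc(Oc3cc(CCc4cc(Cl)c(O)c(Cl)c4)cc(OC)c3OC)c2)cc1Br | intermediate
16 | ring A phenoxonium ion (not isolated) | O=C1C(Br)=CC(CCc2cccc(Oc3cc(CCc4cc(Cl)c(O)c(Cl)c4)cc(OC)c3OC)c2)=C[C+]1Br | intermediate
17 | macrocyclic 6-aryloxy-2,6-dibromocyclohexa-2,4-dienone (racemic) | O=C1C(Br)=CC2=CC1(Br)Oc1c(Cl)cc(cc1Cl)CCc1cc(OC)c(OC)c(c1)Oc1cccc(c1)CC2 | intermediate
18 | macrocyclic bromophenol | Oc1c(Br)cc2cc1Oc1c(Cl)cc(cc1Cl)CCc1cc(OC)c(OC)c(c1)Oc1cccc(c1)CC2 | intermediate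
19 | macrocyclic methoxyphenol (ring B dichloro) | COc1cc2cc(c1O)Oc1c(Cl)cc(cc1Cl)CCc1cc(OC)c(OC)c(c1)Oc1cccc(c1)CC2 | intermediate
20 | dechlorinated macrocycle (trimethyl ether) | COc1cc2cc(c1O)Oc1ccc(cc1)CCc1cc(OC)c(OC)c(c1)Oc1cccc(c1)CC2 | intermediate
21 | CNP0511668.0 | Oc1cc2cc(c1O)Oc1ccc(cc1)CCc1cc(O)c(O)c(c1)Oc1cccc(c1)CC2 | target

**Step count**
Total: 14 steps. Longest linear sequence: 12 steps (1 → 2 → 4 → 5 → 9 → 13 → 14 → 15 → 17 → 18 → 19 → 20 → 21).

**Steps most likely to fail**

Step 10. The phenoxonium ion may be intercepted by methanol or by a second molecule faster than the 19-membered ring closes, and competing oxidation of the dichlorophenol or over-oxidation of the dienone may erode the material. The fallback forms the same ring A carbon–oxygen bond with reversed polarity, by copper-catalysed coupling; it sets out from 5 and comes back at 21. Wittig olefination of 5 with 4-(methoxymethoxy)benzaldehyde (K2CO3, 18-crown-6, CH2Cl2) would give diethyl [3-(2,3-dimethoxy-5-{2-[4-(methoxymethoxy)phenyl]ethenyl}phenoxy)benzyl]phosphonate F1. Horner–Wadsworth–Emmons reaction with 3-bromo-4,5-dimethoxybenzaldehyde (KOtBu, THF) would give the bromo bis-stilbene F2, and diimide reduction (TsNHNH2, NaOAc) the bromo bis-bibenzyl MOM ether F3. HCl in MeOH would free the ring B phenol of the bromo seco phenol F4. Intramolecular Ullmann etherification (CuI, picolinic acid, K3PO4, DMSO, 90 °C, slow addition at high dilution) would close the macrocyclic tetramethyl ether F5, which BBr3 converts into 21.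

Step 12. Copper-mediated hydrodebromination of ring A, slow exchange on the electron-rich phenoxide, or methoxide attack at the aryl chlorides may compete. The fallback sets out from 18 and comes back at 21. O-methylation (MeI, K2CO3, acetone) would give the bromo methyl ether F6. Miyaura borylation (Pd(dppf)Cl2, B2pin2, KOAc, dioxane, 90 °C) would give the pinacol boronate F7, and oxidation (H2O2, NaOH, THF, 0 °C) the dichloro phenol F8. Hydrogenolysis (H2, Pd/C, Et3N) would give the dechlorinated phenol F9, and BBr3 then gives 21.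

Step 2. Coupling of the ortho-methoxy phenoxide may be slow, with reduction of the aryl bromide or arylation of the benzylic hydroxyl competing. The fallback is a room-temperature Chan–Lam coupling; it sets out from 3 (with 1) and comes back at 4. Miyaura borylation of 3 (Pd(dppf)Cl2, B2pin2, KOAc) would give diethyl [3-(4,4,5,5-tetramethyl-1,3,2-dioxaborolan-2-yl)benzyl]phosphonate F10. Cleavage with NaIO4 and NH4OAc in aqueous acetone would give {3-[(diethoxyphosphoryl)methyl]phenyl}boronic acid F11. Coupling with 1 (Cu(OAc)2, pyridine, 4 Å molecular sieves, CH2Cl2, air, rt) would give diethyl [3-(5-formyl-2,3-dimethoxyphenoxy)benzyl]phosphonate F12, which NaBH4 in MeOH reduces to 4.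

**Further compounds**
F1 | step 10 | diethyl [3-(2,3-dimethoxy-5-{2-[4-(methoxymethoxy)phenyl]ethenyl}phenoxy)benzyl]phosphonate | CCOP(=O)(Cc1cccc(Oc2cc(C=Cc3ccc(OCOC)cc3)cc(OC)c2OC)c1)OCC
F2 | step 10 | bromo bis-stilbene (ring A 3-bromo-4,5-dimethoxyphenyl, ring B 4-MOM-oxyphenyl) | COCOc1ccc(C=Cc2cc(OC)c(OC)c(Oc3cccc(/C=C/c4cc(Br)c(OC)c(OC)c4)c3)c2)cc1
F3 | step 10 | bromo bis-bibenzyl MOM ether | COCOc1ccc(CCc2cc(OC)c(OC)c(Oc3cccc(CCc4cc(Br)c(OC)c(OC)c4)c3)c2)cc1
F4 | step 10 | bromo seco phenol | Oc1ccc(CCc2cc(OC)c(OC)c(Oc3cccc(CCc4cc(Br)c(OC)c(OC)c4)c3)c2)cc1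
F5 | step 10 | macrocyclic tetramethyl ether of the target | COc1cc2cc(c1OC)Oc1ccc(cc1)CCc1cc(OC)c(OC)c(c1)Oc1cccc(c1)CC2
F6 | step 12 | bromo methyl ether of 18 | COc1c(Br)cc2cc1Oc1c(Cl)cc(cc1Cl)CCc1cc(OC)c(OC)c(c1)Oc1cccc(c1)CC2
F7 | step 12 | ring A pinacol boronate | COc1c(B3OC(C)(C)C(C)(C)O3)cc2cc1Oc1c(Cl)cc(cc1Cl)CCc1cc(OC)c(OC)c(c1)Oc1cccc(c1)CC2
F8 | step 12 | dichloro phenol (ring A 3-aryloxy-4-methoxy-5-hydroxy) | COc1c(O)cc2cc1Oc1c(Cl)cc(cc1Cl)CCc1cc(OC)c(OC)c(c1)Oc1cccc(c1)CC2
F9 | step 12 | dechlorinated phenol | COc1c(O)cc2cc1Oc1ccc(cc1)CCc1cc(OC)c(OC)c(c1)Oc1cccc(c1)CC2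
F10 | step 2 | diethyl [3-(4,4,5,5-tetramethyl-1,3,2-dioxaborolan-2-yl)benzyl]phosphonate | CCOP(=O)(Cc1cccc(c1)B1OC(C)(C)C(C)(C)O1)OCC
F11 | step 2 | {3-[(diethoxyphosphoryl)methyl]phenyl}boronic acid | CCOP(=O)(Cc1cccc(c1)B(O)O)OCC
F12 | step 2 | diethyl [3-(5-formyl-2,3-dimethoxyphenoxy)benzyl]phosphonate | CCOP(=O)(Cc1cccc(Oc2cc(C=O)cc(OC)c2OC)c1)OCC
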